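The quinone ring is disconnected at C5–C6, between the methoxy-bearing carbon and the only ring CH. Four of the six ring carbons (C1, C2, C4, C5) are at carbonyl level, so the ring is the enol form of a cyclohexane-1,2,4,5-tetrone and C5–C6 is a Claisen bond between a methyl ketone and a 2-oxo ester. The key step is a Dieckmann-type closure of an acyclic methyl 2,4,5-trioxohexanoate that already carries the (8Z,11Z)-pentadecadienyl chain at C3; it delivers the fully oxygenated quinone in one operation, without an oxidant. Site-selective O-methylation at C5 ends the route.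

Key step: step 6

Remark: the ring is numbered as in the quinone name (C1 and C4 carbonyl, C2 hydroxyl, C3 chain, C5 methoxy, C6 H). The 2,5-dihydroxy-1,4-benzoquinone intermediate is written as the tautomer with hydroxyl groups on C2 and C5; its other tautomer is the same compound.

Step 1
Reactants: 1 non-8-yn-1-ol; 2 1-bromohex-2-yne
Product: 3 pentadeca-8,11-diyn-1-ol
Conditions: CuI (20 mol %), Cs2CO3, DMF, rt
Reagents that add atoms: none
Why: Copper-catalysed coupling of a terminal alkyne (through its copper acetylide) with a propargylic bromide should give the skipped 1,4-diyne by SN2 displacement, and the free hydroxyl group is tolerated.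

Step 2
Reactants: 3 pentadeca-8,11-diyn-1-ol
Product: 4 (8Z,11Z)-pentadeca-8,11-dien-1-ol
Conditions: H2 (1 atm), Pd/CaCO3 poisoned with Pb(OAc)2 (Lindlar catalyst), quinoline, EtOAc, rt
Reagents that add atoms: none
Why: Lindlar semihydrogenation delivers hydrogen syn to each alkyne from the poisoned palladium surface, which sets both Z alkenes and should stop at the diene.

Step 3
Reactants: 4 (8Z,11Z)-pentadeca-8,11-dien-1-ol
Product: 5 (8Z,11Z)-1-iodopentadeca-8,11-diene
Conditions: I2, PPh3, imidazole, CH2Cl2, 0 °C to rt
Reagents that add atoms: iodine, II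
Why: Appel-type iodination, in which the alkoxyphosphonium ion of the primary alcohol is displaced by iodide in an SN2 step that leaves the skipped diene untouched.

Step 4
Reactants: 5 (8Z,11Z)-1-iodopentadeca-8,11-diene; 6 3,3-dimethoxybutan-2-one
Product: 7 (12Z,15Z)-2,2-dimethoxynonadeca-12,15-dien-3-one
Conditions: 6 (2 equiv), LiN(i-Pr)2, THF, −78 °C; then 5, DMPU, −78 °C to 0 °C
Reagents that add atoms: none
Why: Alkylation of a ketone lithium enolate: 6 can enolise only towards its acetyl methyl group because the other flank is the quaternary ketal carbon, and the primary iodide should react by SN2 with the enolate, which is used in excess to suppress dialkylation.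

Step 5
Reactants: 7 (12Z,15Z)-2,2-dimethoxynonadeca-12,15-dien-3-one; 8 dimethyl oxalate
Product: 10 methyl 2,4,5-trioxo-3-[(8Z,11Z)-pentadeca-8,11-dien-1-yl]hexanoate, via ketal-protected dioxo ester 9 (not isolated)
Conditions: LiN(SiMe3)2, THF, −78 °C; 8, −78 °C to rt; then 2 M aq. HCl, THF, rt
Reagents that add atoms: water, O
Why: Crossed Claisen condensation, in which the only enolisable position of 7 (C4) is acylated by non-enolisable dimethyl oxalate and the step is driven by deprotonation of the 2,4-dioxo ester, after which aqueous acid should hydrolyse the dimethyl ketal and release the C5 ketone.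

Step 6
Reactants: 10 methyl 2,4,5-trioxo-3-[(8Z,11Z)-pentadeca-8,11-dien-1-yl]hexanoate
Product: 11 2,5-dihydroxy-3-[(8Z,11Z)-pentadeca-8,11-dien-1-yl]cyclohexa-2,5-diene-1,4-dione
Conditions: NaOMe (3 equiv), MeOH (0.02 M), 0 °C to rt; then 1 M aq. HCl
Reagents that add atoms: none
Why: Methoxide first removes C3–H of the 1,3-dicarbonyl unit and then reversibly forms the enolate of the C6 methyl ketone, which adds to the C1 ester carbonyl and expels methoxide (Dieckmann-type intramolecular Claisen condensation). The closest known reaction type is the alkoxide-induced ring closure of oxo esters to cyclic 1,3-diones, as in the base-mediated condensation of 2-oxo esters to 2,5-dihydroxy-1,4-benzoquinones. The ring closes in a 6-(enolendo)-exo-trig mode to the cyclohexane-1,2,4,5-tetrone, which is the keto tautomer of quinone 11, so no oxidant is needed. No stereocenter is formed, and the Z,Z-diene should not be touched by methoxide at room temperature. The step needs C-acylation at the ester in preference to aldol addition to the C2 or C4 ketone and to intermolecular aldol reaction of the acetyl group: the enolate across C2–C3–C4 switches off both ketones, aldol adducts and O-acylated forms are reversible under methoxide, high dilution disfavours intermolecular reaction, and the doubly deprotonated dihydroxyquinone is the thermodynamic sink.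

Step 7
Reactants: 11 2,5-dihydroxy-3-[(8Z,11Z)-pentadeca-8,11-dien-1-yl]cyclohexa-2,5-diene-1,4-dione
Product: 12 sorgoleone-360, 2-hydroxy-5-methoxy-3-[(8Z,11Z)-pentadeca-8,11-dien-1-yl]cyclohexa-2,5-diene-1,4-dione
Conditions: MeOH, H2SO4 (cat.), rt
Reagents that add atoms: methanol, CO
Why: Acid-catalysed addition–elimination of methanol (Fischer-type esterification of the vinylogous acid) should occur at the hydroxyl-bearing carbon next to C6–H, because the hydroxyl flanked by the C3 chain is shielded and its ether would be twisted out of conjugation.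

Compound list
1 | non-8-yn-1-ol | C#CCCCCCCCO | starting material
2 | 1-bromohex-2-yne | CCCC#CCBr | starting material
3 | pentadeca-8,11-diyn-1-ol | CCCC#CCC#CCCCCCCCO | intermediate
4 | (8Z,11Z)-pentadeca-8,11-dien-1-ol | CCC/C=C\C/C=C\CCCCCCCO | intermediate
5 | (8Z,11Z)-1-iodopentadeca-8,11-diene | CCC/C=C\C/C=C\CCCCCCCI | intermediate
6 | 3,3-dimethoxybutan-2-one | CC(=O)C(C)(OC)OC | starting material
7 | (12Z,15Z)-2,2-dimethoxynonadeca-12,15-dien-3-one | CCC/C=C\C/C=C\CCCCCCCCC(=O)C(C)(OC)OC | intermediate
8 | dimethyl oxalate | COC(=O)C(=O)OC | starting material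
9 | methyl 5,5-dimethoxy-2,4-dioxo-3-[(8Z,11Z)-pentadeca-8,11-dien-1-yl]hexanoate | CCC/C=C\C/C=C\CCCCCCCC(C(=O)C(=O)OC)C(=O)C(C)(OC)OC | intermediate
10 | methyl 2,4,5-trioxo-3-[(8Z,11Z)-pentadeca-8,11-dien-1-yl]hexanoate (in equilibrium with enol and cyclic hemiketal forms) | CCC/C=C\C/C=C\CCCCCCCC(C(=O)C(=O)OC)C(=O)C(C)=O | intermediate
11 | 2,5-dihydroxy-3-[(8Z,11Z)-pentadeca-8,11-dien-1-yl]cyclohexa-2,5-diene-1,4-dione | CCC/C=C\C/C=C\CCCCCCCC1=C(O)C(=O)C=C(O)C1=O | intermediate
12 | sorgoleone-360, 2-hydroxy-5-methoxy-3-[(8Z,11Z)-pentadeca-8,11-dien-1-yl]cyclohexa-2,5-diene-1,4-dione | CCC/C=C\C/C=C\CCCCCCCC1=C(O)C(=O)C=C(OC)C1=O | target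

Total step count: 7
Longest linear sequence: 7 steps (1 → 3 → 4 → 5 → 7 → 10 → 11 → 12); compounds 2, 6 and 8 are bought.

Steps most likely to fail

Step 6. The acetyl ketone of 10 may enter intermolecular aldol oligomerisation, or methoxide may attack the contiguous carbonyl array, before the methyl enolate reaches the ester. The fallback gives up the ring construction and attaches the chain to a purchased ring. It sets out from alcohol 4, which is oxidised with Dess–Martin periodinane (CH2Cl2, NaHCO3, rt) to (8Z,11Z)-pentadeca-8,11-dienal F1. The aldehyde is then joined to an excess of commercial 2,5-dihydroxy-1,4-benzoquinone by organocatalytic reductive alkylation (L-proline cat., Hantzsch ester, CH2Cl2, rt): Knoevenagel condensation at the nucleophilic ring carbon followed by hydride transfer to the quinone methide should give 11, where the route is rejoined.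

Step 7. Methylation may lose site selectivity, with ether formation at the hindered C2 oxygen or at both oxygens. The fallback protects both oxygens and releases only the unhindered one. It sets out from 11: Ac2O and pyridine should give 2,5-diacetoxy-3-[(8Z,11Z)-pentadeca-8,11-dien-1-yl]cyclohexa-2,5-diene-1,4-dione F2. Brief methanolysis (NaHCO3, MeOH, 0 °C) should cleave the unhindered C5 acetate first and give 2-acetoxy-5-hydroxy-3-[(8Z,11Z)-pentadeca-8,11-dien-1-yl]cyclohexa-2,5-diene-1,4-dione F3. MeI and Ag2O in CH2Cl2 then methylate the only free hydroxyl to give 2-acetoxy-5-methoxy-3-[(8Z,11Z)-pentadeca-8,11-dien-1-yl]cyclohexa-2,5-diene-1,4-dione F4. K2CO3 in MeOH at 0 °C removes the C2 acetate and returns to 12.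

Step 4. The enolate alkylation may be slow with the unactivated iodide, so that proton exchange between product and enolate leads to dialkylation or the enolate decomposes. The fallback uses a stabilised enolate and removes the activating group afterwards. It sets out from iodide 5, which alkylates commercial methyl 4,4-dimethoxy-3-oxopentanoate (K2CO3, acetone, reflux) to give methyl (10Z,13Z)-2-(2,2-dimethoxypropanoyl)heptadeca-10,13-dienoate F5. Krapcho demethoxycarbonylation (LiCl, wet DMSO, 140 °C) then returns to ketone 7.

Further compounds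
F1 | step 6 | (8Z,11Z)-pentadeca-8,11-dienal | CCC/C=C\C/C=C\CCCCCCC=O
F2 | step 7 | 2,5-diacetoxy-3-[(8Z,11Z)-pentadeca-8,11-dien-1-yl]cyclohexa-2,5-diene-1,4-dione | CCC/C=C\C/C=C\CCCCCCCC1=C(OC(C)=O)C(=O)C=C(OC(C)=O)C1=O
F3 | step 7 | 2-acetoxy-5-hydroxy-3-[(8Z,11Z)-pentadeca-8,11-dien-1-yl]cyclohexa-2,5-diene-1,4-dione | CCC/C=C\C/C=C\CCCCCCCC1=C(OC(C)=O)C(=O)C=C(O)C1=O
F4 | step 7 | 2-acetoxy-5-methoxy-3-[(8Z,11Z)-pentadeca-8,11-dien-1-yl]cyclohexa-2,5-diene-1,4-dione | CCC/C=C\C/C=C\CCCCCCCC1=C(OC(C)=O)C(=O)C=C(OC)C1=O
F5 | step 4 | methyl (10Z,13Z)-2-(2,2-dimethoxypropanoyl)heptadeca-10,13-dienoate | CCC/C=C\C/C=C\CCCCCCCC(C(=O)OC)C(=O)C(C)(OC)OC
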